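**Plan**

- Retrosynthesis: the C9'=C10' alkene is cut first (olefination of a C9' aldehyde with a cinnamyl phosphonate), and the acetic acid arm is traced back to a vinyl group on C3. Both C–O bonds of the dioxolane (C5–O1 and C3–O2) are then cut to give O2 and a vinylcyclopropane.
- Enabling feature: in the ring O1–O2–C3–C4–C5, C3 (methyl, acid arm) and C5 (methyl, branched chain) are quaternary carbons linked only through the C4 methylene. C3–C4–C5 is therefore carried as a cyclopropane whose strained C3–C5 bond is exchanged for the O1–O2 bridge once a radical is generated beside C3 from the vinyl group.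
- The cyclopropane goes back to a tetrasubstituted allylic alcohol (Simmons–Smith), a methyl ketone (Horner–Wadsworth–Emmons), a linear enone (conjugate methyl addition) and non-8-en-1-ol (cross-metathesis).
- Forward order: chain C2'–C9' with its silyl ether (steps 1–3), cyclopropane on the ketone carbon (steps 4–8), dioxolane as the only ring formed (step 9), then acid and (E,E)-phenyldiene (steps 10–14).
- Stereochemistry: C2' (R) comes from a ligand-controlled copper-catalysed addition of MeMgBr. C3 and C5 arise together in the radical step without absolute control and with only a weak cis-dimethyl preference, so the (3R,5R) isomer is isolated by chromatography. The C9'=C10' bond is set E in the last step and the styryl bond is carried in E.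

Key step: step 9

Assumption: the (R,S) enantiomer of the Josiphos ligand is taken to deliver methyl to the enone face that gives the (4R) ketone in step 3; this sense is not verified here, and if it is opposite the commercially available (S,R) ligand is used with no other change.

**Route**

Step 1
Reactants: 1 non-8-en-1-ol; 2 tert-butyl(chloro)diphenylsilane
Product: 3 tert-butyl(non-8-en-1-yloxy)diphenylsilane
Conditions: imidazole, CH2Cl2, 0 °C to rt
Reagents that add atoms: tert-butyl(chloro)diphenylsilane, CC(C)(C)[Si](Cl)(c1ccccc1)c1ccccc1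
Why: Silylation of a primary alcohol gives a tert-butyldiphenylsilyl ether that should withstand the Grignard, hydride, zinc carbenoid, radical, borane and oxidation steps up to step 12.

Step 2
Reactants: 3 tert-butyl(non-8-en-1-yloxy)diphenylsilane; 4 but-3-en-2-one
Product: 5 (3E)-11-[(tert-butyldiphenylsilyl)oxy]undec-3-en-2-one
Conditions: second-generation Grubbs catalyst RuCl2(=CHPh)(PCy3)(H2IMes) (3 mol %), 4 (3 equiv), CH2Cl2, 40 °C
Reagents that add atoms: but-3-en-2-one, CC(=O)C=C
Why: Olefin cross-metathesis of a terminal alkene with an electron-poor vinyl ketone favours the cross product and the E enone, with ethene as the only co-product.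

Step 3
Reactants: 5 (3E)-11-[(tert-butyldiphenylsilyl)oxy]undec-3-en-2-one; 6 methylmagnesium bromide
Product: 7 (4R)-11-[(tert-butyldiphenylsilyl)oxy]-4-methylundecan-2-one
Conditions: CuBr·SMe2 (5 mol %), (R)-1-[(S)-2-(diphenylphosphino)ferrocenyl]ethyldicyclohexylphosphine [(R,S)-Josiphos] (6 mol %), 6 (1.2 equiv), t-BuOMe, −75 °C, slow addition of 5; aq NH4Cl
Reagents that add atoms: methylmagnesium bromide, C[Mg]Br
Why: Copper-catalysed asymmetric conjugate addition of a Grignard reagent to a linear (E)-enone, in which the ferrocenyl diphosphine on monovalent copper selects the enone face and sets C4 of 7 (C2' of the target) as R, 1,2-addition being suppressed in t-BuOMe at low temperature.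

Step 4
Reactants: 7 (4R)-11-[(tert-butyldiphenylsilyl)oxy]-4-methylundecan-2-one; 8 triethyl 2-phosphonopropionate
Product: 9 ethyl (2E/Z,5R)-12-[(tert-butyldiphenylsilyl)oxy]-2,3,5-trimethyldodec-2-enoate (mixture of alkene isomers)
Conditions: NaH (3 equiv), 8 (3 equiv), THF, 0 °C then reflux
Reagents that add atoms: triethyl 2-phosphonopropionate, CCOC(=O)C(C)P(=O)(OCC)OCC
Why: Horner–Wadsworth–Emmons olefination of an unhindered methyl ketone with an α-methyl phosphonate anion gives the tetrasubstituted enoate; the E/Z ratio does not matter because both alkene carbons become ring carbons whose relative configuration is erased in step 9, and the β-stereocentre cannot epimerise.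

Step 5
Reactants: 9 ethyl (2E/Z,5R)-12-[(tert-butyldiphenylsilyl)oxy]-2,3,5-trimethyldodec-2-enoate
Product: 10 (2E/Z,5R)-12-[(tert-butyldiphenylsilyl)oxy]-2,3,5-trimethyldodec-2-en-1-ol (mixture of alkene isomers)
Conditions: i-Bu2AlH (2.5 equiv), CH2Cl2, −78 to 0 °C; aq potassium sodium tartrate
Reagents that add atoms: none
Why: Reduction of an α,β-unsaturated ester with i-Bu2AlH by two 1,2-hydride transfers gives the allylic alcohol that directs step 6.

Step 6
Reactants: 10 (2E/Z,5R)-12-[(tert-butyldiphenylsilyl)oxy]-2,3,5-trimethyldodec-2-en-1-ol; 11 diiodomethane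
Product: 12 {1,2-dimethyl-2-[(2R)-9-[(tert-butyldiphenylsilyl)oxy]-2-methylnonyl]cyclopropyl}methanol (mixture of ring diastereomers)
Conditions: Et2Zn (3 equiv), 11 (6 equiv), CH2Cl2, 0 °C to rt; aq NH4Cl
Reagents that add atoms: diiodomethane, ICI
Why: Simmons–Smith cyclopropanation with Et2Zn/CH2I2 is accelerated by the allylic zinc alkoxide and is fast on electron-rich tetrasubstituted alkenes; its facial sense and the alkene geometry need no control because both ring carbons are re-formed in step 9.

Step 7
Reactants: 12 {1,2-dimethyl-2-[(2R)-9-[(tert-butyldiphenylsilyl)oxy]-2-methylnonyl]cyclopropyl}methanol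
Product: 13 1,2-dimethyl-2-[(2R)-9-[(tert-butyldiphenylsilyl)oxy]-2-methylnonyl]cyclopropane-1-carbaldehyde (mixture of ring diastereomers)
Conditions: Dess–Martin periodinane, CH2Cl2, 0 °C to rt
Reagents that add atoms: none
Why: Dess–Martin oxidation of a neopentyl-type primary alcohol gives an aldehyde with no α-hydrogen, which can neither enolise nor epimerise.

Step 8
Reactants: 13 1,2-dimethyl-2-[(2R)-9-[(tert-butyldiphenylsilyl)oxy]-2-methylnonyl]cyclopropane-1-carbaldehyde; 14 methyltriphenylphosphonium bromide
Product: 15 1-ethenyl-1,2-dimethyl-2-[(2R)-9-[(tert-butyldiphenylsilyl)oxy]-2-methylnonyl]cyclopropane (mixture of ring diastereomers)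
Conditions: 14 (2 equiv), KOt-Bu (1.9 equiv), THF, 0 °C to rt
Reagents that add atoms: methyltriphenylphosphonium bromide, C[P+](c1ccccc1)(c1ccccc1)c1ccccc1.[Br-]
Why: Wittig methylenation with the unstabilised ylide tolerates the hindered, non-enolisable aldehyde and installs the vinyl group that accepts the thiyl radical in step 9.

Step 9
Reactants: 15 1-ethenyl-1,2-dimethyl-2-[(2R)-9-[(tert-butyldiphenylsilyl)oxy]-2-methylnonyl]cyclopropane; 16 dioxygen
Product: 17 (3R,5R)-3-ethenyl-3,5-dimethyl-5-[(2R)-9-[(tert-butyldiphenylsilyl)oxy]-2-methylnonyl]-1,2-dioxolane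
Conditions: PhSSPh (0.2 equiv), AIBN (0.1 equiv), O2 (1 atm), MeCN/PhH, hν (sunlamp), 0 °C; silica chromatography, then preparative HPLC
Reagents that add atoms: dioxygen, O=O
Why: PhS• (from PhSSPh, AIBN and light) adds reversibly to the vinyl terminus, the cyclopropylcarbinyl radical opens at the bond between the two methyl-bearing ring carbons to give the tertiary radical at the future C5, this radical captures O2 (C5–O1), and the peroxyl radical adds to the methyl-bearing carbon of the allylic sulfide (C3–O2) before β-scission expels PhS•, which restores the vinyl group and carries the chain. The closest known reaction type is the thiyl- or selenyl-radical-catalysed [3+2] oxygenation of vinylcyclopropanes to 3-vinyl-1,2-dioxolanes, applied here to a 1,2-dialkyl-1-vinylcyclopropane. The dioxolane, the only ring formed, closes by 5-exo-trig attack of the oxygen radical, the 6-endo mode not being competitive. C5 is created by O2 capture at a planar tertiary radical with no facial bias from the remote C2' centre, and C3 is set relative to C5 in a chair-like closure in which the chain methylene on C5 prefers the pseudo-equatorial site, which favours the cis-dimethyl relation only weakly because methyl and methylene differ little in size. The step needs ring opening toward the tertiary radical, which the methyl group on each ring carbon and the release of ring strain secure, and every ring diastereomer of 15 converges on the same open-chain radical. All four C3/C5 diastereomers are therefore expected, and 17 is to be isolated by separating cis from trans on silica and the two cis isomers by preparative HPLC.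

Step 10
Reactants: 17 (3R,5R)-3-ethenyl-3,5-dimethyl-5-[(2R)-9-[(tert-butyldiphenylsilyl)oxy]-2-methylnonyl]-1,2-dioxolane; 18 9-borabicyclo[3.3.1]nonane; 19 sodium perborate tetrahydrate
Product: 21 2-{(3S,5R)-3,5-dimethyl-5-[(2R)-9-[(tert-butyldiphenylsilyl)oxy]-2-methylnonyl]-1,2-dioxolan-3-yl}ethan-1-ol, via B-alkyl-9-borabicyclo[3.3.1]nonane 20 (not isolated)
Conditions: 18 (0.5 M in THF, 1.5 equiv), THF, 0 °C to rt; then 19, H2O, rt
Reagents that add atoms: sodium perborate tetrahydrate, O.O.O.O.[Na+].[O-]OB=O (hydroxyl oxygen of 21); 9-borabicyclo[3.3.1]nonane, B1C2CCCC1CCC2 (boron and bicycle of 20 only)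
Why: Anti-Markovnikov hydroboration–oxidation with the bulky 9-borabicyclononane places boron on the terminal carbon only, and dialkyl peroxides are known to survive hydroboration and perborate oxidation, so the primary alcohol should form with the ring intact (the C3 descriptor changes to S only through ligand priorities).

Step 11
Reactants: 21 2-{(3S,5R)-3,5-dimethyl-5-[(2R)-9-[(tert-butyldiphenylsilyl)oxy]-2-methylnonyl]-1,2-dioxolan-3-yl}ethan-1-ol; 22 water
Product: 24 2-{(3R,5R)-3,5-dimethyl-5-[(2R)-9-[(tert-butyldiphenylsilyl)oxy]-2-methylnonyl]-1,2-dioxolan-3-yl}acetic acid, via dioxolan-3-ylacetaldehyde 23 (not isolated)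
Conditions: TEMPO (0.2 equiv), PhI(OAc)2 (2.2 equiv), MeCN/H2O 1:1, rt
Reagents that add atoms: water, O
Why: Nitroxyl-catalysed oxidation takes the primary alcohol through the aldehyde hydrate to the carboxylic acid under non-basic, non-reducing conditions that should leave the O–O bond and the silyl ether untouched.

Step 12
Reactants: 24 2-{(3R,5R)-3,5-dimethyl-5-[(2R)-9-[(tert-butyldiphenylsilyl)oxy]-2-methylnonyl]-1,2-dioxolan-3-yl}acetic acid
Product: 25 2-{(3R,5R)-5-[(2R)-9-hydroxy-2-methylnonyl]-3,5-dimethyl-1,2-dioxolan-3-yl}acetic acid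
Conditions: HF·pyridine, THF/pyridine, 0 °C to rt
Reagents that add atoms: none
Why: Fluoride-mediated desilylation with pyridine-buffered HF frees the primary alcohol without exposing the β-peroxy acid to strong base or to a reductant.

Step 13
Reactants: 25 2-{(3R,5R)-5-[(2R)-9-hydroxy-2-methylnonyl]-3,5-dimethyl-1,2-dioxolan-3-yl}acetic acid
Product: 26 2-{(3R,5R)-3,5-dimethyl-5-[(2R)-2-methyl-9-oxononyl]-1,2-dioxolan-3-yl}acetic acid
Conditions: Dess–Martin periodinane (1.3 equiv), CH2Cl2, 0 °C to rt
Reagents that add atoms: none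
Why: Dess–Martin oxidation converts the primary alcohol into the aldehyde in the presence of the free acid and the peroxide, neither of which is oxidised under these conditions.

Step 14
Reactants: 26 2-{(3R,5R)-3,5-dimethyl-5-[(2R)-2-methyl-9-oxononyl]-1,2-dioxolan-3-yl}acetic acid; 27 diethyl [(2E)-3-phenylprop-2-en-1-yl]phosphonate
Product: 28 2-{(3R,5R)-3,5-dimethyl-5-[(2R,9E,11E)-2-methyl-12-phenyldodeca-9,11-dien-1-yl]-1,2-dioxolan-3-yl}acetic acid
Conditions: 27 (3 equiv), NaN(SiMe3)2 (3 equiv), THF, −78 °C; then 26, −78 to 0 °C; then 1 M HCl to pH 3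
Reagents that add atoms: diethyl [(2E)-3-phenylprop-2-en-1-yl]phosphonate, CCOP(=O)(OCC)C/C=C/c1ccccc1
Why: Horner–Wadsworth–Emmons olefination with the allylic phosphonate anion, used in excess so that one equivalent is spent on the acid, should give the new C9'=C10' bond mainly E, while the E styryl bond is carried in from 27 and the carboxylate form shields the β-peroxy acid from elimination.

**Compound list**

1 | non-8-en-1-ol | OCCCCCCCC=C | starting material
2 | tert-butyl(chloro)diphenylsilane | CC(C)(C)[Si](Cl)(c1ccccc1)c1ccccc1 | starting material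
3 | tert-butyl(non-8-en-1-yloxy)diphenylsilane | C=CCCCCCCCO[Si](c1ccccc1)(c1ccccc1)C(C)(C)C | intermediate
4 | but-3-en-2-one | CC(=O)C=C | starting material
5 | (3E)-11-[(tert-butyldiphenylsilyl)oxy]undec-3-en-2-one | CC(=O)/C=C/CCCCCCCO[Si](c1ccccc1)(c1ccccc1)C(C)(C)C | intermediate
6 | methylmagnesium bromide | C[Mg]Br | starting material
7 | (4R)-11-[(tert-butyldiphenylsilyl)oxy]-4-methylundecan-2-one | C[C@H](CCCCCCCO[Si](c1ccccc1)(c1ccccc1)C(C)(C)C)CC(C)=O | intermediate
8 | triethyl 2-phosphonopropionate | CCOC(=O)C(C)P(=O)(OCC)OCC | starting material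
9 | ethyl (2E/Z,5R)-12-[(tert-butyldiphenylsilyl)oxy]-2,3,5-trimethyldodec-2-enoate (alkene isomers) | C[C@H](CCCCCCCO[Si](c1ccccc1)(c1ccccc1)C(C)(C)C)CC(C)=C(C)C(=O)OCC | intermediate
10 | (2E/Z,5R)-12-[(tert-butyldiphenylsilyl)oxy]-2,3,5-trimethyldodec-2-en-1-ol (alkene isomers) | C[C@H](CCCCCCCO[Si](c1ccccc1)(c1ccccc1)C(C)(C)C)CC(C)=C(C)CO | intermediate
11 | diiodomethane | ICI | starting material
12 | {1,2-dimethyl-2-[(2R)-9-[(tert-butyldiphenylsilyl)oxy]-2-methylnonyl]cyclopropyl}methanol (ring diastereomers) | C[C@H](CCCCCCCO[Si](c1ccccc1)(c1ccccc1)C(C)(C)C)CC1(C)CC1(C)CO | intermediate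
13 | 1,2-dimethyl-2-[(2R)-9-[(tert-butyldiphenylsilyl)oxy]-2-methylnonyl]cyclopropane-1-carbaldehyde (ring diastereomers) | C[C@H](CCCCCCCO[Si](c1ccccc1)(c1ccccc1)C(C)(C)C)CC1(C)CC1(C)C=O | intermediate
14 | methyltriphenylphosphonium bromide | C[P+](c1ccccc1)(c1ccccc1)c1ccccc1.[Br-] | starting material
15 | 1-ethenyl-1,2-dimethyl-2-[(2R)-9-[(tert-butyldiphenylsilyl)oxy]-2-methylnonyl]cyclopropane (ring diastereomers) | C[C@H](CCCCCCCO[Si](c1ccccc1)(c1ccccc1)C(C)(C)C)CC1(C)CC1(C)C=C | intermediate
16 | dioxygen | O=O | starting material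
17 | (3R,5R)-3-ethenyl-3,5-dimethyl-5-[(2R)-9-[(tert-butyldiphenylsilyl)oxy]-2-methylnonyl]-1,2-dioxolane | C[C@H](CCCCCCCO[Si](c1ccccc1)(c1ccccc1)C(C)(C)C)C[C@]1(C)C[C@](C)(C=C)OO1 | intermediate
18 | 9-borabicyclo[3.3.1]nonane | B1C2CCCC1CCC2 | starting material
19 | sodium perborate tetrahydrate | O.O.O.O.[Na+].[O-]OB=O | starting material
20 | 9-(2-{(3S,5R)-3,5-dimethyl-5-[(2R)-9-[(tert-butyldiphenylsilyl)oxy]-2-methylnonyl]-1,2-dioxolan-3-yl}ethyl)-9-borabicyclo[3.3.1]nonane (formed in the flask in step 10) | C[C@H](CCCCCCCO[Si](c1ccccc1)(c1ccccc1)C(C)(C)C)C[C@]1(C)C[C@](C)(CCB2C3CCCC2CCC3)OO1 | intermediate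
21 | 2-{(3S,5R)-3,5-dimethyl-5-[(2R)-9-[(tert-butyldiphenylsilyl)oxy]-2-methylnonyl]-1,2-dioxolan-3-yl}ethan-1-ol | C[C@H](CCCCCCCO[Si](c1ccccc1)(c1ccccc1)C(C)(C)C)C[C@]1(C)C[C@](C)(CCO)OO1 | intermediate
22 | water | O | starting material
23 | 2-{(3R,5R)-3,5-dimethyl-5-[(2R)-9-[(tert-butyldiphenylsilyl)oxy]-2-methylnonyl]-1,2-dioxolan-3-yl}acetaldehyde (formed in the flask in step 11) | C[C@H](CCCCCCCO[Si](c1ccccc1)(c1ccccc1)C(C)(C)C)C[C@]1(C)C[C@](C)(CC=O)OO1 | intermediate
24 | 2-{(3R,5R)-3,5-dimethyl-5-[(2R)-9-[(tert-butyldiphenylsilyl)oxy]-2-methylnonyl]-1,2-dioxolan-3-yl}acetic acid | C[C@H](CCCCCCCO[Si](c1ccccc1)(c1ccccc1)C(C)(C)C)C[C@]1(C)C[C@](C)(CC(=O)O)OO1 | intermediate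
25 | 2-{(3R,5R)-5-[(2R)-9-hydroxy-2-methylnonyl]-3,5-dimethyl-1,2-dioxolan-3-yl}acetic acid | C[C@H](CCCCCCCO)C[C@]1(C)C[C@](C)(CC(=O)O)OO1 | intermediate
26 | 2-{(3R,5R)-3,5-dimethyl-5-[(2R)-2-methyl-9-oxononyl]-1,2-dioxolan-3-yl}acetic acid | C[C@H](CCCCCCC=O)C[C@]1(C)C[C@](C)(CC(=O)O)OO1 | intermediate
27 | diethyl [(2E)-3-phenylprop-2-en-1-yl]phosphonate (diethyl cinnamylphosphonate) | CCOP(=O)(OCC)C/C=C/c1ccccc1 | starting material
28 | 2-{(3R,5R)-3,5-dimethyl-5-[(2R,9E,11E)-2-methyl-12-phenyldodeca-9,11-dien-1-yl]-1,2-dioxolan-3-yl}acetic acid | C[C@H](CCCCCC/C=C/C=C/c1ccccc1)C[C@]1(C)C[C@](C)(CC(=O)O)OO1 | target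

**Step count and risks**

Total steps: 14. Longest linear sequence: 14 steps, from non-8-en-1-ol.

Step 9 carries the highest risk. The process at fault would be the lack of facial control: O2 adds to either face of the planar C5 radical and the 5-exo closure tells methyl from methylene only weakly. The material is therefore spread over four C3/C5 diastereomers, and the two cis-dimethyl isomers, which differ only in how the ring relates to C2', may not separate as lipophilic silyl ethers. The fallback replaces direct chromatography by separation through a covalent derivative. It sets out from 21, obtained as the unresolved cis pair by taking the mixed cis fraction of 17 through step 10. Acylation with 3,5-dinitrobenzoyl chloride (pyridine, CH2Cl2) should give the 2-(dioxolan-3-yl)ethyl 3,5-dinitrobenzoate F1 together with its (3R,5S) isomer. The π-acidic ester group, three atoms from C3, is intended to allow fractional crystallisation or preparative HPLC on a π-donor or polysaccharide chiral stationary phase. Methanolysis (K2CO3, MeOH, 0 °C) of pure F1 comes back to the route at 21. The configuration of the isomer carried forward would be secured by X-ray analysis of a crystalline ester or by comparison of 28 with the natural acid.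

Step 10 is the second risk. The process at fault would be cleavage of the O–O bond by the borane or by the B-alkyl intermediate, or slow hydroboration beside the quaternary C3. The fallback replaces hydroboration by oxidative cleavage and one-carbon homologation, sets out from 17 and returns at 24. Ozonolysis (O3, CH2Cl2, −78 °C; Me2S) should give the non-enolisable (3R,5R)-dioxolane-3-carbaldehyde F2. Wittig reaction with methoxymethylidenetriphenylphosphorane (from (methoxymethyl)triphenylphosphonium chloride and KN(SiMe3)2, THF, −78 to 0 °C) would give the (3R,5R)-3-(2-methoxyethenyl)dioxolane F3. Hydrolysis of the enol ether (TsOH·H2O, acetone/H2O) gives aldehyde 23, here isolated, and NaClO2/NaH2PO4/2-methylbut-2-ene in t-BuOH/H2O re-enters the route at 24.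

Step 14 is the third risk. The process at fault would be incomplete E selectivity at the new C9'=C10' bond, whose geometric isomers would be hard to part from 28, together with base-induced opening of the β-peroxy carboxylate by the excess amide base. The fallback builds the diene in two E-selective olefinations with the C11'=C12' bond made last, sets out from 26 and comes back at 28. The stabilised ylide (triphenylphosphoranylidene)acetaldehyde (2 equiv, CH2Cl2, rt to 40 °C), which needs no added base, should give the (2R,9E)-2-methyl-11-oxoundec-9-enyl dioxolane acetic acid F4. Horner–Wadsworth–Emmons reaction of F4 with the anion of diethyl benzylphosphonate (NaN(SiMe3)2, THF, −78 to 0 °C), reliably E-selective with enals, then gives 28.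

Further compounds
F1 | step 9 | 2-{(3S,5R)-3,5-dimethyl-5-[(2R)-9-[(tert-butyldiphenylsilyl)oxy]-2-methylnonyl]-1,2-dioxolan-3-yl}ethyl 3,5-dinitrobenzoate | C[C@H](CCCCCCCO[Si](c1ccccc1)(c1ccccc1)C(C)(C)C)C[C@]1(C)C[C@](C)(CCOC(=O)c2cc(cc(c2)[N+](=O)[O-])[N+](=O)[O-])OO1
F2 | step 10 | (3R,5R)-3,5-dimethyl-5-[(2R)-9-[(tert-butyldiphenylsilyl)oxy]-2-methylnonyl]-1,2-dioxolane-3-carbaldehyde | C[C@H](CCCCCCCO[Si](c1ccccc1)(c1ccccc1)C(C)(C)C)C[C@]1(C)C[C@](C)(C=O)OO1
F3 | step 10 | (3R,5R)-3-(2-methoxyethenyl)-3,5-dimethyl-5-[(2R)-9-[(tert-butyldiphenylsilyl)oxy]-2-methylnonyl]-1,2-dioxolane (E/Z mixture) | C[C@H](CCCCCCCO[Si](c1ccccc1)(c1ccccc1)C(C)(C)C)C[C@]1(C)C[C@](C)(C=COC)OO1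
F4 | step 14 | 2-{(3R,5R)-3,5-dimethyl-5-[(2R,9E)-2-methyl-11-oxoundec-9-en-1-yl]-1,2-dioxolan-3-yl}acetic acid | C[C@H](CCCCCC/C=C/C=O)C[C@]1(C)C[C@](C)(CC(=O)O)OO1
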